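## Retrosynthetic overview

1. Target ⇐ oxidation at C9 and site-selective tigloylation at O8 of a 7β-isopropenyl-8α,9β-diol.
2. That diol ⇐ 7α,8α-epoxy-9β-ol by alkoxide-directed, trans-diaxial isopropenyl transfer from aluminium (the new step; makes the C7–C11 bond and sets C7).
3. 1α-OAc and 10α-H (trans ring fusion) ⇐ hydroboration–oxidation of a Δ1(10) alkene; the epoxy alcohol ⇐ a cross-conjugated dienone (site-selective nucleophilic epoxidation, Luche reduction).
4. Ring A (formed second) ⇐ Shapiro vinyllithium + acrolein, then ring-closing metathesis onto a C5 allyl group.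
5. Ring B (present from the start) = 2-methylcyclohex-2-enone; C4 and C5 are set by copper-catalysed asymmetric conjugate methylation and enolate allylation.

Atom labels (eremophilane numbering): decalin carbons C1–C10; C5 is the methyl-bearing ring-fusion carbon, C10 the other; C4 carries the secondary methyl, C1 the acetate, C7 the isopropenyl, C8 the tiglate, C9 the ketone; ring B = C1–C5 + C10, ring A = C5–C10; β = face of the C5 methyl, α = the opposite face.

Assumption: the phosphoramidite enantiomer in step 1 is the one that gives the (S) β-carbon (its antipode gives the enantiomeric series); compounds 8 and 9 are carried as mixtures of C9 carbinol epimers that converge in step 5.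

## Route

Step 1
Reactants: 1 2-methylcyclohex-2-en-1-one
Product: 4 (2R,3S)-2-allyl-2,3-dimethylcyclohexan-1-one, via aluminium enolate 2 (not isolated), via lithium aluminate enolate 3 (not isolated)
Conditions: Me3Al, Cu(O2CC4H3S) (copper thiophene-2-carboxylate, 2 mol%), (S)-BINOL-derived N,N-bis[(R)-1-phenylethyl]phosphoramidite (4 mol%), Et2O, −30 °C; then MeLi, THF/DMPU, allyl iodide, −30 → 0 °C
Reagents that add atoms: trimethylaluminium, C[Al](C)C; allyl iodide, C=CCI
Why: Copper-catalysed asymmetric conjugate addition sets C4 (S) under ligand control, and the regiodefined enolate, made more nucleophilic as its aluminate, is C-allylated anti to the neighbouring methyl (pseudo-axial to avoid allylic strain), which gives the cis-dimethyl quaternary centre C5 (R).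

Step 2
Reactants: 4 (2R,3S)-2-allyl-2,3-dimethylcyclohexan-1-one
Product: 5 (E)-N'-[(2R,3S)-2-allyl-2,3-dimethylcyclohexylidene]-2,4,6-triisopropylbenzenesulfonohydrazide
Conditions: 2,4,6-triisopropylbenzenesulfonohydrazide, HCl (cat.), MeCN, rt
Reagents that add atoms: 2,4,6-triisopropylbenzenesulfonohydrazide, CC(C)c1cc(C(C)C)c(S(=O)(=O)NN)c(C(C)C)c1
Why: Acid-catalysed hydrazone condensation; the sulfonamide nitrogen turns away from the quaternary carbon and so lies syn to the only α-CH2, as the Shapiro reaction needs.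

Step 3
Reactants: 5 (E)-N'-[(2R,3S)-2-allyl-2,3-dimethylcyclohexylidene]-2,4,6-triisopropylbenzenesulfonohydrazide
Product: 8 1-[(5S,6R)-6-allyl-5,6-dimethylcyclohex-1-en-1-yl]prop-2-en-1-ol (both carbinol epimers), via hydrazone dianion 6 (not isolated), via vinyllithium 7 (not isolated)
Conditions: n-BuLi (2.2 equiv), THF, −78 → 0 °C; then acrolein, −78 °C; then H2O
Reagents that add atoms: acrolein, C=CC=O
Why: Shapiro reaction: syn α-deprotonation, loss of sulfinate and N2 give the C10 vinyllithium (the alkene can only be Δ1(10) because C5 has no hydrogen), which adds 1,2 to acrolein; the uncontrolled carbinol centre is erased in step 5.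

Step 4
Reactants: 8 1-[(5S,6R)-6-allyl-5,6-dimethylcyclohex-1-en-1-yl]prop-2-en-1-ol
Product: 9 (4aR,5S)-4a,5-dimethyl-1,4,4a,5,6,7-hexahydronaphthalen-1-ol (both C9 epimers; Δ7 and Δ1(10))
Conditions: second-generation Grubbs catalyst, RuCl2(=CHPh)(PCy3)(H2IMes) (3 mol%), CH2Cl2, 40 °C
Reagents that add atoms: none
Why: Ring-closing metathesis of the two monosubstituted alkenes closes ring A as a cyclohexene and leaves the trisubstituted Δ1(10) alkene untouched.

Step 5
Reactants: 9 (4aR,5S)-4a,5-dimethyl-1,4,4a,5,6,7-hexahydronaphthalen-1-ol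
Product: 10 (4aR,5S)-4a,5-dimethyl-4a,5,6,7-tetrahydronaphthalen-1(4H)-one
Conditions: MnO2, CH2Cl2, rt
Reagents that add atoms: none
Why: Allylic oxidation of the doubly allylic alcohol converges both epimers on the cross-conjugated dienone.

Step 6
Reactants: 10 (4aR,5S)-4a,5-dimethyl-4a,5,6,7-tetrahydronaphthalen-1(4H)-one
Product: 11 7α,8α-epoxy-4β,5β-dimethyl-Δ1(10)-octalin-9-one
Conditions: 30% H2O2 (1.2 equiv), NaOH (cat.), MeOH, −10 → 0 °C
Reagents that add atoms: hydrogen peroxide, OO
Why: Weitz–Scheffer nucleophilic epoxidation picks the α-unsubstituted Δ7 enone over the α-substituted exocyclic one, and hydroperoxide attacks C7 anti to the pseudo-axial C5 methyl, which places the epoxide on the α face and so sets the C8–O stereocentre.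

Step 7
Reactants: 11 7α,8α-epoxy-4β,5β-dimethyl-Δ1(10)-octalin-9-one
Product: 12 7α,8α-epoxy-4β,5β-dimethyl-Δ1(10)-octalin-9β-ol
Conditions: NaBH4, CeCl3·7H2O, MeOH, −78 → −20 °C
Reagents that add atoms: none
Why: Luche 1,2-reduction: hydride enters from the α face, away from the syn-axial C5 methyl, to give the axial 9β-alcohol trans to the epoxide; this centre is temporary but its β configuration is what step 10 uses.

Step 8
Reactants: 12 7α,8α-epoxy-4β,5β-dimethyl-Δ1(10)-octalin-9β-ol
Product: 14 7α,8α-epoxy-4β,5β-dimethyl-10αH-decalin-1α,9β-diol, via alkylborane 13 (not isolated)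
Conditions: BH3·THF (3 equiv), THF, 0 °C → rt; then NaBO3·4H2O, H2O, rt
Reagents that add atoms: sodium perborate, [Na+].[O-]OB=O
Why: Hydroboration–oxidation: borane adds syn from the α face (the β face is blocked by the C5 methyl and the C9 alkoxyborane) with boron on the less substituted C1, which sets 10α-H (trans-decalin) and, after oxidation with retention, the equatorial 1α-OH.

Step 9
Reactants: 14 7α,8α-epoxy-4β,5β-dimethyl-10αH-decalin-1α,9β-diol
Product: 15 1α-acetoxy-7α,8α-epoxy-4β,5β-dimethyl-10αH-decalin-9β-ol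
Conditions: Ac2O (1.1 equiv), pyridine, CH2Cl2, 0 °C
Reagents that add atoms: acetic anhydride, CC(=O)OC(C)=O
Why: Site-selective acetylation: the equatorial C1 hydroxyl reacts, while the axial C9 hydroxyl syn to the angular methyl does not.

Step 10
Reactants: 15 1α-acetoxy-7α,8α-epoxy-4β,5β-dimethyl-10αH-decalin-9β-ol
Product: 17 1α-acetoxy-10αH-eremophil-11-ene-8α,9β-diol (7β-isopropenyl), via alkoxyalane 16 (not isolated)
Conditions: Me2Al–C(CH3)=CH2 (3 equiv; pre-formed from isopropenylmagnesium bromide and Me2AlCl, magnesium salts filtered off), toluene, −40 °C → rt; then aq. KNaC4H4O6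
Reagents that add atoms: dimethyl(prop-1-en-2-yl)alane, C=C(C)[Al](C)C (made in the flask from isopropenylmagnesium bromide, C=C(C)[Mg]Br, and Me2AlCl, C[Al](C)Cl)
Why: Proposed new method: the axial C9–OH protonates one Al–CH3 to give a bound alkoxy(methyl)(isopropenyl)alane that sits 1,3-syn-axial to C7 on the β face, a second alane molecule activates the epoxide oxygen on the α face, and the sp2 ligand (which migrates in preference to methyl) is handed to the back side of the C7–O bond through a six-membered chair-like transition state, so the epoxide opens trans-diaxially (Fürst–Plattner) with inversion at C7 to give 7β-isopropenyl and 8α-OH, the internal delivery offsetting the syn-axial C5 methyl that would slow an external nucleophile; the closest known reaction type is the hydroxyl-directed opening of epoxides by dialkyl(alkynyl)alanes and the C3-selective opening of 2,3-epoxy alcohols by trialkylalanes, whereas directed transfer of an alkenyl group, and delivery across a 1,3-diaxial relationship, has not been shown.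

Step 11
Reactants: 17 1α-acetoxy-10αH-eremophil-11-ene-8α,9β-diol
Product: 18 1α-acetoxy-8α-tigloyloxy-10αH-eremophil-11-en-9β-ol
Conditions: tigloyl chloride, pyridine, DMAP (cat.), CH2Cl2, 0 °C → rt
Reagents that add atoms: tigloyl chloride, C/C=C(\C)C(=O)Cl
Why: DMAP-catalysed acylation takes the C8 hydroxyl on the open α face, while the C9 hydroxyl, flanked on the β face by the angular methyl and the isopropenyl group, stays free; the trans-diaxial diol cannot pass the acyl group on.

Step 12
Reactants: 18 1α-acetoxy-8α-tigloyloxy-10αH-eremophil-11-en-9β-ol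
Product: 19 1α-acetoxy-8α-tigloyloxy-10αH-eremophil-11-en-9-one (CNP0138236.1)
Conditions: Dess–Martin periodinane, pyridine, CH2Cl2, 0 °C → rt
Reagents that add atoms: none
Why: Dess–Martin oxidation under buffered, non-basic conditions turns the last free hydroxyl into the C9 ketone without epimerising C10 or eliminating the β-acetate.

## Compound list

1 | 2-methylcyclohex-2-en-1-one | CC1=CCCCC1=O | starting material
2 | dimethylaluminium (S)-2,3-dimethylcyclohex-1-en-1-olate | C[C@H]1CCCC(O[Al](C)C)=C1C | intermediate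
3 | lithium trimethyl[(S)-2,3-dimethylcyclohex-1-en-1-olato]aluminate | [Li+].C[C@H]1CCCC(O[Al-](C)(C)C)=C1C | intermediate
4 | (2R,3S)-2-allyl-2,3-dimethylcyclohexan-1-one | C=CC[C@@]1(C)C(=O)CCC[C@@H]1C | intermediate
5 | (E)-N'-[(2R,3S)-2-allyl-2,3-dimethylcyclohexylidene]-2,4,6-triisopropylbenzenesulfonohydrazide | C=CC[C@@]1(C)/C(=N/NS(=O)(=O)c2c(C(C)C)cc(C(C)C)cc2C(C)C)CCC[C@@H]1C | intermediate
6 | dilithium N,α-carbon dianion of hydrazone 5 | [Li+].[Li+].C=CC[C@@]1(C)C([CH-]CC[C@@H]1C)=N[N-]S(=O)(=O)c1c(C(C)C)cc(C(C)C)cc1C(C)C | intermediate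
7 | [(5S,6R)-6-allyl-5,6-dimethylcyclohex-1-en-1-yl]lithium | C=CC[C@@]1(C)C([Li])=CCC[C@@H]1C | intermediate
8 | 1-[(5S,6R)-6-allyl-5,6-dimethylcyclohex-1-en-1-yl]prop-2-en-1-ol, both carbinol epimers | C=CC[C@@]1(C)C(C(O)C=C)=CCC[C@@H]1C | intermediate
9 | (4aR,5S)-4a,5-dimethyl-1,4,4a,5,6,7-hexahydronaphthalen-1-ol, both C9 epimers | OC1C=CC[C@@]2(C)C1=CCC[C@@H]2C | intermediate
10 | (4aR,5S)-4a,5-dimethyl-4a,5,6,7-tetrahydronaphthalen-1(4H)-one | O=C1C=CC[C@@]2(C)C1=CCC[C@@H]2C | intermediate
11 | 7α,8α-epoxy-4β,5β-dimethyl-Δ1(10)-octalin-9-one | O=C1[C@@H]2O[C@@H]2C[C@@]3(C)C1=CCC[C@@H]3C | intermediate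
12 | 7α,8α-epoxy-4β,5β-dimethyl-Δ1(10)-octalin-9β-ol | O[C@H]1[C@@H]2O[C@@H]2C[C@@]3(C)C1=CCC[C@@H]3C | intermediate
13 | 1α-boryl-9β-boryloxy-7α,8α-epoxy-4β,5β-dimethyl-10αH-decalin | [BH2]O[C@H]1[C@@H]2O[C@@H]2C[C@@]3(C)[C@H]1[C@@H]([BH2])CC[C@@H]3C | intermediate
14 | 7α,8α-epoxy-4β,5β-dimethyl-10αH-decalin-1α,9β-diol | O[C@H]1[C@@H]2O[C@@H]2C[C@@]3(C)[C@H]1[C@@H](O)CC[C@@H]3C | intermediate
15 | 1α-acetoxy-7α,8α-epoxy-4β,5β-dimethyl-10αH-decalin-9β-ol | O[C@H]1[C@@H]2O[C@@H]2C[C@@]3(C)[C@H]1[C@@H](OC(C)=O)CC[C@@H]3C | intermediate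
16 | methyl(prop-1-en-2-yl)aluminium 9β-alkoxide of 15 | C=C(C)[Al](C)O[C@H]1[C@@H]2O[C@@H]2C[C@@]3(C)[C@H]1[C@@H](OC(C)=O)CC[C@@H]3C | intermediate
17 | 1α-acetoxy-10αH-eremophil-11-ene-8α,9β-diol (7β-isopropenyl) | C=C(C)[C@H]1C[C@@]2(C)[C@H]([C@@H](O)[C@@H]1O)[C@@H](OC(C)=O)CC[C@@H]2C | intermediate
18 | 1α-acetoxy-8α-tigloyloxy-10αH-eremophil-11-en-9β-ol | C=C(C)[C@H]1C[C@@]2(C)[C@H]([C@@H](O)[C@@H]1OC(=O)/C(C)=C/C)[C@@H](OC(C)=O)CC[C@@H]2C | intermediate
19 | (1S,4S,5R,7R,8R,10S)-1-acetoxy-8-[(E)-2-methylbut-2-enoyloxy]eremophil-11-en-9-one, CNP0138236.1 | C=C(C)[C@H]1C[C@@]2(C)[C@H](C(=O)[C@@H]1OC(=O)/C(C)=C/C)[C@@H](OC(C)=O)CC[C@@H]2C | target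

## Step count and risks

Total step count: 12. Longest linear sequence: 12 steps (fully linear from 1).

The three steps most likely to fail:

**Step 10 (the new step).** The bound alkoxyalane may be too weak a nucleophile, or methyl may transfer instead of isopropenyl. The fallback uses known chemistry and runs from 15 back to 17. The same hydroxyl-directed opening is run in its established sp-carbon form with dimethyl(ethynyl)alane (ethynylmagnesium bromide + Me2AlCl, toluene, 0 °C → rt). The small linear alkynyl group is delivered to C7 to give 1α-acetoxy-7β-ethynyl-4β,5β-dimethyl-10αH-decalin-8α,9β-diol F1. Negishi zirconium-catalysed methylalumination (Me3Al, Cp2ZrCl2, CH2Cl2, 0 °C → rt) then adds CH3–Al across the terminal alkyne, methyl on the internal carbon, to give the alkenylalane F2 (not isolated). Hydrolysis of F2 leaves the isopropenyl group of 17.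

**Step 11.** The C8 hydroxyl is axial and crowded, and ring A of 17 is strained, so acylation with the bulky tigloyl chloride may be slow or may touch O9. The fallback runs from 17 back to 18 and builds the ester double bond after acylation. O8 is acylated with the small, highly reactive 2-(diethoxyphosphoryl)propanoyl chloride (pyridine, CH2Cl2, 0 °C) to give 1α-acetoxy-8α-[2-(diethoxyphosphoryl)propanoyloxy]-10αH-eremophil-11-en-9β-ol F3. Horner–Wadsworth–Emmons olefination with acetaldehyde (LiCl, DBU, MeCN, 0 °C) then gives the (E)-2-methylbut-2-enoate 18.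

**Step 8.** Borane may reduce the neighbouring epoxide (helped by the C9 alkoxyborane), or hydroboration of the hindered trisubstituted alkene may stall. The fallback runs from 12 straight to 15, skipping 14, by acridinium photoredox anti-Markovnikov hydroacetoxylation (9-mesityl-10-methylacridinium tetrafluoroborate 5 mol%, PhSSPh 10 mol%, AcOH, 2,6-lutidine, 1,2-dichloroethane, blue LEDs, rt). Only the trisubstituted alkene is oxidised to its radical cation, acetate attacks C1 from the α face, and the C10 radical takes hydrogen from thiophenol on the same open face. This fallback makes no new compound (F0).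

## Further compounds

F0 | step 8 | none | none
F1 | step 10 | 1α-acetoxy-7β-ethynyl-4β,5β-dimethyl-10αH-decalin-8α,9β-diol | C#C[C@H]1C[C@@]2(C)[C@H]([C@@H](O)[C@@H]1O)[C@@H](OC(C)=O)CC[C@@H]2C
F2 | step 10 | (E)-2-methylalk-1-enyl(dimethyl)alane from F1, both hydroxyls as dimethylaluminium alkoxides | C[Al](C)/C=C(\C)[C@H]1C[C@@]2(C)[C@H]([C@@H](O[Al](C)C)[C@@H]1O[Al](C)C)[C@@H](OC(C)=O)CC[C@@H]2C
F3 | step 11 | 1α-acetoxy-8α-[2-(diethoxyphosphoryl)propanoyloxy]-10αH-eremophil-11-en-9β-ol | C=C(C)[C@H]1C[C@@]2(C)[C@H]([C@@H](O)[C@@H]1OC(=O)C(C)P(=O)(OCC)OCC)[C@@H](OC(C)=O)CC[C@@H]2C
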